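Rings are lettered A–H from the 3,5-dihydroxyphenoxy end (B and C = dibenzofuran, D = dioxin-fused ring, E–F = biaryl, G, terminal H). Ring C: c1 (furan O), c2 (H), c3 (OH), c4 and c5 (dioxin O, c5 on the bay side), c6 (bond to b5). Ring D: d1 (O to c5), d2 and d4 (OH), d3 (H), d5 (O to ring E), d6 (O to c4). Ring B: b1 (O to ring A), b2 and b4 (OH), b3 (H), b5, b6 (furan O).
Feature used: c5, which carries the bay-side dioxin oxygen, and c6, which carries the C–C bond to ring B, are neighbours. A c5≡c6 aryne can therefore take up the d1 oxygen at c5 and leave a carbanion, then an iodide, at c6.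
Disconnections, backwards: sixteen benzyl ethers (H2); furan c1–O–b6 (Pd C–H/C–O cyclisation, b6–H being the only free ortho C–H); ether d5–O–E (Ullmann, E–F–G–H bromide); biaryl c6–b5 (Suzuki, A–B boronate); dioxin c5–O–d1 (aryne); ether c4–O–d6 (SNAr on a 2-fluoroisophthalaldehyde whose formyl groups become d1-OH and d5-OH by Baeyer–Villiger oxidation).
Design points: the c4–O–d6 ether is made without copper because ring C already holds the iodide. Ring D stays mirror-symmetric with d1-OH and d5-OH both free, so the aryne closure desymmetrises it and leaves d5-OH for ring E. c1 carries the only MOM ether and all permanent groups are benzyl. The E–F axis comes from an early Ullmann homocoupling.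
Ring order: dioxin (step 11), then furan (step 29); all benzene rings come from purchased phenols.

Key step: step 11

Remark: the target SMILES has no stereodescriptor, so the tetra-ortho-oxygenated E–F axis is made and carried as the racemate; the c6–b5 axis of 46–48 vanishes on furan closure, so rotamer mixtures there are of no consequence.

Step 1
Reactants: 1 2,4,6-trihydroxybenzaldehyde
Product: 2 2,6-dihydroxy-4-(methoxymethoxy)benzaldehyde
Conditions: MOMCl (1.0 equiv), K2CO3 (1.0 equiv), acetone, 0 °C to rt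
Reagents that add atoms: chloromethyl methyl ether COCCl
Why: Williamson-type MOM protection: with one equivalent each of base and MOMCl the para hydroxyl (future c1-O), the most acidic one and the only one outside the hydrogen-bond chelate with the formyl group, should react first, and any bis-MOM ether is removed by chromatography.

Step 2
Reactants: 2 2,6-dihydroxy-4-(methoxymethoxy)benzaldehyde
Product: 3 2-(benzyloxy)-6-hydroxy-4-(methoxymethoxy)benzaldehyde
Conditions: BnBr (1.05 equiv), K2CO3, DMF, rt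
Reagents that add atoms: benzyl bromide BrCc1ccccc1
Why: Williamson etherification: once one of the two equivalent ortho hydroxyls is benzylated (future c3-OBn) the last hydroxyl is locked in a strong hydrogen bond to the aldehyde and stays free, the selectivity routinely used for acylphloroglucinols.

Step 3
Reactants: 3 2-(benzyloxy)-6-hydroxy-4-(methoxymethoxy)benzaldehyde
Product: 4 6-(benzyloxy)-2-hydroxy-3-iodo-4-(methoxymethoxy)benzaldehyde
Conditions: NIS (1.05 equiv), DMF, 0 °C to rt
Reagents that add atoms: N-iodosuccinimide O=C1CCC(=O)N1I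
Why: Electrophilic aromatic iodination: the carbon between the free hydroxyl and the MOM ether (ortho to OH, para to OBn, future c6) is more accessible than the carbon between two ethers, in line with the 3-halogenation known for 2-hydroxy-4,6-dialkoxybenzaldehydes and acetophenones.

Step 4
Reactants: 4 6-(benzyloxy)-2-hydroxy-3-iodo-4-(methoxymethoxy)benzaldehyde; 5 4-chlorobenzenesulfonyl chloride
Product: 6 3-(benzyloxy)-2-formyl-6-iodo-5-(methoxymethoxy)phenyl 4-chlorobenzenesulfonate
Conditions: K2CO3, acetone, rt to 40 °C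
Reagents that add atoms: none
Why: O-Sulfonylation of a phenol: the chelated hydroxyl (future c5-O) is the only nucleophile left, and the 4-chlorobenzenesulfonate is the leaving group suited to magnesium-based aryne generation because it resists attack at sulfur.

Step 5
Reactants: 6 3-(benzyloxy)-2-formyl-6-iodo-5-(methoxymethoxy)phenyl 4-chlorobenzenesulfonate
Product: 8 3-(benzyloxy)-2-hydroxy-6-iodo-5-(methoxymethoxy)phenyl 4-chlorobenzenesulfonate, via aryl formate 7 (not isolated)
Conditions: mCPBA, CH2Cl2, rt; then MeOH, K2CO3 (cat.), 0 °C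
Reagents that add atoms: 3-chloroperoxybenzoic acid OOC(=O)c1cccc(Cl)c1
Why: Baeyer–Villiger (Dakin-type) oxidation: the ortho benzyloxy and para MOM-oxy donors make the aryl group migrate, formate 7 is transesterified by methanol far faster than the aryl sulfonate is touched, and iodide and MOM ether are inert to the peracid.

Step 6
Reactants: 9 5-fluorobenzene-1,3-diol
Product: 10 1,3-bis(benzyloxy)-5-fluorobenzene
Conditions: BnBr (2.2 equiv), K2CO3, DMF, 50 °C
Reagents that add atoms: benzyl bromide BrCc1ccccc1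
Why: Williamson etherification of a simple resorcinol, for which C-benzylation is not a concern.

Step 7
Reactants: 10 1,3-bis(benzyloxy)-5-fluorobenzene
Product: 11 1,5-bis(benzyloxy)-2,4-dibromo-3-fluorobenzene
Conditions: NBS (2.05 equiv), MeCN, 0 °C to rt, dark
Reagents that add atoms: N-bromosuccinimide O=C1CCC(=O)N1Br
Why: Electrophilic aromatic bromination: each bromine enters para to one benzyloxy group and ortho to the other, that is at the two carbons flanking fluorine, as in the 2,6-dihalogenation of 5-substituted resorcinol diethers, while the polar solvent and darkness exclude benzylic bromination.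

Step 8
Reactants: 11 1,5-bis(benzyloxy)-2,4-dibromo-3-fluorobenzene
Product: 16 4,6-bis(benzyloxy)-2-fluorobenzene-1,3-dicarbaldehyde, via aryllithium 12 (not isolated), via bromo amino-alkoxide 13 (not isolated), via lithiated amino-alkoxide 14 (not isolated), via bis(amino-alkoxide) 15 (not isolated)
Conditions: n-BuLi (1.05 equiv), THF, −78 °C; DMF (1.1 equiv); n-BuLi (1.15 equiv), −78 °C; DMF (2 equiv); aq. HCl
Reagents that add atoms: N,N-dimethylformamide CN(C)C=O
Why: Bromine–lithium exchange and formylation run twice in one flask: the tetrahedral lithium amino-alkoxide 13 masks the first aldehyde during the second exchange, exchange outruns benzylic deprotonation, and at −78 °C the ortho-fluoroaryllithiums do not lose LiF.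

Step 9
Reactants: 8 3-(benzyloxy)-2-hydroxy-6-iodo-5-(methoxymethoxy)phenyl 4-chlorobenzenesulfonate; 16 4,6-bis(benzyloxy)-2-fluorobenzene-1,3-dicarbaldehyde
Product: 17 3-(benzyloxy)-2-[3,5-bis(benzyloxy)-2,6-diformylphenoxy]-6-iodo-5-(methoxymethoxy)phenyl 4-chlorobenzenesulfonate
Conditions: K2CO3, DMF, rt to 40 °C
Reagents that add atoms: none
Why: Nucleophilic aromatic substitution (SNAr): the fluoride between two ortho formyl groups is displaced even by the hindered c4 phenoxide near room temperature, which builds the tetra-ortho-substituted c4–O–d6 ether without any metal, so the ring C iodide and sulfonate are left alone.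

Step 10
Reactants: 17 3-(benzyloxy)-2-[3,5-bis(benzyloxy)-2,6-diformylphenoxy]-6-iodo-5-(methoxymethoxy)phenyl 4-chlorobenzenesulfonate
Product: 19 3-(benzyloxy)-2-[3,5-bis(benzyloxy)-2,6-dihydroxyphenoxy]-6-iodo-5-(methoxymethoxy)phenyl 4-chlorobenzenesulfonate, via bis(formate) 18 (not isolated)
Conditions: mCPBA (3 equiv), CH2Cl2, rt; then MeOH, K2CO3 (cat.), 0 °C, argon
Reagents that add atoms: 3-chloroperoxybenzoic acid OOC(=O)c1cccc(Cl)c1
Why: Double Baeyer–Villiger oxidation: each formyl group has ortho and para oxygen donors so the aryl group migrates, mild methanolysis of 18 frees the two equivalent hydroxyls d1-OH and d5-OH, and sulfonate, iodide and MOM ether survive.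

Step 11
Reactants: 19 3-(benzyloxy)-2-[3,5-bis(benzyloxy)-2,6-dihydroxyphenoxy]-6-iodo-5-(methoxymethoxy)phenyl 4-chlorobenzenesulfonate
Product: 23 4,7,9-tris(benzyloxy)-1-iodo-2-(methoxymethoxy)dibenzo[b,e][1,4]dioxin-6-ol, via magnesiated sulfonate 20 (not isolated), via ring C aryne 21 (not isolated), via cyclised aryl Grignard 22 (not isolated)
Conditions: iPrMgCl (3.1 equiv), THF (0.02 M), −78 °C, 1 h; warm to rt, 2 h; I2 (1.2 equiv), −40 to 0 °C; aq. Na2S2O3, NH4Cl
Reagents that add atoms: iodine II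
Why: Two equivalents of iPrMgCl convert the two ring D hydroxyls, which are equivalent through the mirror plane of ring D, into chloromagnesium phenoxides, and the third exchanges the c6 iodide, an exchange speeded by the neighbouring sulfonate and the chelating MOM oxygen, to give 20, which holds at −78 °C. On warming, 20 expels chloromagnesium 4-chlorobenzenesulfonate from c5 and becomes the c5≡c6 aryne 21. Either phenoxide oxygen adds to c5 and closes the six-membered dioxin ring (atoms O, d1, d6, O, c4, c5), so the second dioxin C–O bond is made by intramolecular nucleophilic addition to the aryne, while addition to c6 would demand a strained seven-membered meta-bridged ring; the tether therefore decides the regiochemistry, which the opposed inductive effects of the c4 and c1 oxygens would leave open. The charge arrives at c6 as aryl Grignard 22, flanked and stabilised by the MOM and dioxin oxygens, and iodine turns it into iodide 23, whereas the surviving d5 phenoxide has no free ortho or para carbon and is simply reprotonated on work-up. The closest known reaction types are aryne formation from 2-iodoaryl 4-chlorobenzenesulfonates by iodine–magnesium exchange followed by addition of a magnesiated heteroatom nucleophile and capture of the new aryl Grignard by an electrophile, and intramolecular aryne etherification; no stereocentre is created. Close to three equivalents of Grignard reagent and high dilution are what keep isopropyl addition and intermolecular phenoxide addition to the aryne in check.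

Step 12
Reactants: 24 5-bromobenzene-1,3-diol
Product: 25 1,3-bis(benzyloxy)-5-bromobenzene
Conditions: BnBr (2.2 equiv), K2CO3, DMF, 50 °C
Reagents that add atoms: benzyl bromide BrCc1ccccc1
Why: Williamson etherification of a simple resorcinol, giving the common source of rings A, E and F.

Step 13
Reactants: 25 1,3-bis(benzyloxy)-5-bromobenzene
Product: 28 [3,5-bis(benzyloxy)phenyl]boronic acid, via aryllithium 26 (not isolated), via lithium arylborate 27 (not isolated)
Conditions: n-BuLi, THF, −78 °C; B(OiPr)3; 1 M HCl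
Reagents that add atoms: triisopropyl borate CC(C)OB(OC(C)C)OC(C)C; water O
Why: Bromine–lithium exchange and electrophilic borylation: exchange at −78 °C is faster than any deprotonation of the benzyl ethers, and acid hydrolysis of borate 27 releases the boronic acid.

Step 14
Reactants: 29 5-bromo-2,4-dihydroxybenzaldehyde
Product: 30 2,4-bis(benzyloxy)-5-bromobenzaldehyde
Conditions: BnBr (2.4 equiv), K2CO3, DMF, 70 °C
Reagents that add atoms: benzyl bromide BrCc1ccccc1
Why: Williamson etherification, with heating to overcome the hydrogen bond of the ortho hydroxyl; the purchased bromide fixes b5 without any regiochemical question.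

Step 15
Reactants: 30 2,4-bis(benzyloxy)-5-bromobenzaldehyde
Product: 32 2,4-bis(benzyloxy)-5-bromophenol, via aryl formate 31 (not isolated)
Conditions: mCPBA, CH2Cl2, rt; then MeOH, K2CO3 (cat.), 0 °C
Reagents that add atoms: 3-chloroperoxybenzoic acid OOC(=O)c1cccc(Cl)c1
Why: Baeyer–Villiger (Dakin-type) oxidation: ortho and para benzyloxy donors secure aryl migration, so the formyl carbon becomes the b1 oxygen.

Step 16
Reactants: 32 2,4-bis(benzyloxy)-5-bromophenol; 28 [3,5-bis(benzyloxy)phenyl]boronic acid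
Product: 33 1,5-bis(benzyloxy)-2-[3,5-bis(benzyloxy)phenoxy]-4-bromobenzene
Conditions: Cu(OAc)2 (1 equiv), pyridine, 4 Å MS, CH2Cl2, air, rt
Reagents that add atoms: none
Why: Chan–Lam O-arylation: the room-temperature copper-mediated coupling of a phenol with an unhindered arylboronic acid leaves the aryl bromide untouched, which an Ullmann coupling would not.

Step 17
Reactants: 33 1,5-bis(benzyloxy)-2-[3,5-bis(benzyloxy)phenoxy]-4-bromobenzene
Product: 34 2-{2,4-bis(benzyloxy)-5-[3,5-bis(benzyloxy)phenoxy]phenyl}-4,4,5,5-tetramethyl-1,3,2-dioxaborolane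
Conditions: B2pin2, Pd(dppf)Cl2 (5 mol %), KOAc, dioxane, 90 °C
Reagents that add atoms: bis(pinacolato)diboron CC1(C)OB(OC1(C)C)B1OC(C)(C)C(C)(C)O1
Why: Miyaura borylation of a mono-ortho-substituted aryl bromide, for which the weak base KOAc prevents Suzuki homocoupling.

Step 18
Reactants: 1 2,4,6-trihydroxybenzaldehyde
Product: 35 2,4,6-tris(benzyloxy)benzaldehyde
Conditions: BnBr (3.5 equiv), K2CO3, DMF, 60 °C
Reagents that add atoms: benzyl bromide BrCc1ccccc1
Why: Exhaustive Williamson etherification: the formyl group lowers the ring nucleophilicity of the phloroglucinol core, so O-benzylation should prevail over C-benzylation.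

Step 19
Reactants: 35 2,4,6-tris(benzyloxy)benzaldehyde
Product: 37 2,4,6-tris(benzyloxy)phenol, via aryl formate 36 (not isolated)
Conditions: mCPBA, CH2Cl2, rt; then MeOH, K2CO3 (cat.), 0 °C
Reagents that add atoms: 3-chloroperoxybenzoic acid OOC(=O)c1cccc(Cl)c1
Why: Baeyer–Villiger (Dakin-type) oxidation of a very electron-rich benzaldehyde, giving the ring H phenol whose hydroxyl is the future G–O–H oxygen.

Step 20
Reactants: 10 1,3-bis(benzyloxy)-5-fluorobenzene
Product: 39 2,4-bis(benzyloxy)-6-fluorobenzaldehyde, via aryl iminium chloride 38 (not isolated)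
Conditions: POCl3, DMF, 0 to 60 °C; then H2O
Reagents that add atoms: N,N-dimethylformamide CN(C)C=O; water O
Why: Vilsmeier–Haack formylation: attack para to one benzyloxy group and ortho to the other, next to fluorine, is preferred over the crowded carbon between the two ethers, as known for 5-halo and 5-alkyl resorcinol diethers.

Step 21
Reactants: 37 2,4,6-tris(benzyloxy)phenol; 39 2,4-bis(benzyloxy)-6-fluorobenzaldehyde
Product: 40 2,4-bis(benzyloxy)-6-[2,4,6-tris(benzyloxy)phenoxy]benzaldehyde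
Conditions: K2CO3, DMF, 110 °C, argon
Reagents that add atoms: none
Why: SNAr: the ortho formyl group activates the fluoride, the two benzyloxy groups sit meta to the reacting carbon and do not destabilise the Meisenheimer adduct, and the formyl carbon marks the ring G carbon that is to be oxygenated next.

Step 22
Reactants: 40 2,4-bis(benzyloxy)-6-[2,4,6-tris(benzyloxy)phenoxy]benzaldehyde
Product: 42 2,4-bis(benzyloxy)-6-[2,4,6-tris(benzyloxy)phenoxy]phenol, via aryl formate 41 (not isolated)
Conditions: mCPBA, CH2Cl2, rt; then MeOH, K2CO3 (cat.), 0 °C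
Reagents that add atoms: 3-chloroperoxybenzoic acid OOC(=O)c1cccc(Cl)c1
Why: Baeyer–Villiger (Dakin-type) oxidation: ortho aryloxy, ortho benzyloxy and para benzyloxy donors secure aryl migration and deliver the ring G hydroxyl that will be joined to ring F.

Step 23
Reactants: 25 1,3-bis(benzyloxy)-5-bromobenzene
Product: 43 1,5-bis(benzyloxy)-3-bromo-2-iodobenzene
Conditions: NIS (1.05 equiv), TFA (cat.), MeCN, rt
Reagents that add atoms: N-iodosuccinimide O=C1CCC(=O)N1I
Why: Electrophilic aromatic iodination para to one benzyloxy group and next to bromine, the regiochemistry known for 1-bromo-3,5-dialkoxybenzenes.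

Step 24
Reactants: 43 1,5-bis(benzyloxy)-3-bromo-2-iodobenzene (two molecules)
Product: 44 4,4',6,6'-tetrakis(benzyloxy)-2,2'-dibromo-1,1'-biphenyl (racemic)
Conditions: Cu powder (activated, 5 equiv), DMF, 130 °C
Reagents that add atoms: none
Why: Classical Ullmann homocoupling: copper engages the C–I bond well ahead of the C–Br bond and tolerates two ortho substituents per partner, so the tetra-ortho-substituted E–F axis is set early on a small symmetric molecule.

Step 25
Reactants: 44 4,4',6,6'-tetrakis(benzyloxy)-2,2'-dibromo-1,1'-biphenyl (3 equiv); 42 2,4-bis(benzyloxy)-6-[2,4,6-tris(benzyloxy)phenoxy]phenol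
Product: 45 E–F–G–H bromide: 44 in which one bromine is replaced by the oxygen of 42
Conditions: CuI (0.3 equiv), picolinic acid (0.6 equiv), K3PO4, DMSO–dioxane, 100 °C
Reagents that add atoms: none
Why: Ullmann-type diaryl ether synthesis with the CuI–picolinic acid system developed for hindered partners: the excess of symmetric dibromide holds the reaction at monosubstitution (the surplus is recovered), and the bromine-bearing carbon is meta to both ring oxygens and hence not deactivated.

Step 26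
Reactants: 23 4,7,9-tris(benzyloxy)-1-iodo-2-(methoxymethoxy)dibenzo[b,e][1,4]dioxin-6-ol; 34 A–B boronate
Product: 46 A–B–C–D biaryl phenol: 23 in which the c6 iodine is replaced by the b5 carbon of the 2,4-bis(benzyloxy)-5-[3,5-bis(benzyloxy)phenoxy]phenyl group
Conditions: Pd2(dba)3 (5 mol %), SPhos (12 mol %), K3PO4, toluene–H2O, 90 °C, degassed
Reagents that add atoms: none
Why: Suzuki–Miyaura coupling: SPhos-ligated zerovalent palladium inserts into the di-ortho-oxygenated C–I bond and tolerates the free d5 phenol, and since the boronate has one ortho substituent only, the biaryl is just tri-ortho-substituted and protodeboronation is limited.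

Step 27
Reactants: 46 A–B–C–D biaryl phenol; 45 E–F–G–H bromide
Product: 47 eight-ring MOM ether: 46 whose d5 oxygen carries the ring E carbon of 45 in place of bromine
Conditions: CuI (0.5 equiv), picolinic acid (1 equiv), K3PO4, DMSO–dioxane, 100 °C
Reagents that add atoms: none
Why: Ullmann-type diaryl ether synthesis: d5-OH is the only free hydroxyl and an electron-rich phenoxide, no aryl iodide is left to compete, and the natural polarity (2,6-dioxygenated phenol as nucleophile, halide on a carbon meta to the ring oxygens) is respected.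

Step 28
Reactants: 47 eight-ring MOM ether
Product: 48 eight-ring c1 phenol
Conditions: HCl (cat.), THF–MeOH, 50 °C
Reagents that add atoms: none
Why: Acid-catalysed acetal exchange: the MOM group is the only acetal in the molecule, benzyl and diaryl ethers are inert, and the large excess of methanol carries the formaldehyde unit off as dimethoxymethane before it can alkylate an electron-rich ring.

Step 29
Reactants: 48 eight-ring c1 phenol
Product: 49 hexadeca-O-benzyl ether of the target
Conditions: Pd(OAc)2 (10 mol %), 3-nitropyridine (10 mol %), t-BuOOBz (2 equiv), C6F6–DMI, 90 °C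
Reagents that add atoms: none
Why: Phenol-directed C–H activation/C–O cyclisation of a 2-arylphenol to a dibenzofuran: the c1 phenoxide binds divalent palladium, only b6–H can be palladated because b4 carries a benzyloxy group, and oxidation to tetravalent palladium by the perester triggers C–O reductive elimination, so only the required furan regioisomer can form.

Step 30
Reactants: 49 hexadeca-O-benzyl ether of the target
Product: 50 CNP0192765.0
Conditions: H2 (1 atm), Pd(OH)2/C, THF–MeOH, rt; filtration and concentration under argon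
Reagents that add atoms: none
Why: Global hydrogenolysis of aryl benzyl ethers under neutral conditions, which leaves diaryl ethers, the dioxin and the furan intact and spares the oxidation-prone polyphenol any acid or Lewis acid.

Compound list
1 | 2,4,6-trihydroxybenzaldehyde | O=Cc1c(O)cc(O)cc1O | starting material
2 | 2,6-dihydroxy-4-(methoxymethoxy)benzaldehyde | O=Cc1c(O)cc(OCOC)cc1O | intermediate
3 | 2-(benzyloxy)-6-hydroxy-4-(methoxymethoxy)benzaldehyde | O=Cc1c(O)cc(OCOC)cc1OCc1ccccc1 | intermediate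
4 | 6-(benzyloxy)-2-hydroxy-3-iodo-4-(methoxymethoxy)benzaldehyde | O=Cc1c(O)c(I)c(OCOC)cc1OCc1ccccc1 | intermediate
5 | 4-chlorobenzenesulfonyl chloride | O=S(=O)(Cl)c1ccc(Cl)cc1 | starting material
6 | 3-(benzyloxy)-2-formyl-6-iodo-5-(methoxymethoxy)phenyl 4-chlorobenzenesulfonate | O=Cc1c(OS(=O)(=O)c2ccc(Cl)cc2)c(I)c(OCOC)cc1OCc1ccccc1 | intermediate
7 | 3-(benzyloxy)-2-(formyloxy)-6-iodo-5-(methoxymethoxy)phenyl 4-chlorobenzenesulfonate | O=COc1c(OS(=O)(=O)c2ccc(Cl)cc2)c(I)c(OCOC)cc1OCc1ccccc1 | intermediate (not isolated)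
8 | 3-(benzyloxy)-2-hydroxy-6-iodo-5-(methoxymethoxy)phenyl 4-chlorobenzenesulfonate (ring C phenol) | Oc1c(OS(=O)(=O)c2ccc(Cl)cc2)c(I)c(OCOC)cc1OCc1ccccc1 | intermediate
9 | 5-fluorobenzene-1,3-diol | Oc1cc(O)cc(F)c1 | starting material
10 | 1,3-bis(benzyloxy)-5-fluorobenzene | Fc1cc(OCc2ccccc2)cc(OCc2ccccc2)c1 | intermediate
11 | 1,5-bis(benzyloxy)-2,4-dibromo-3-fluorobenzene | Fc1c(Br)c(OCc2ccccc2)cc(OCc2ccccc2)c1Br | intermediate
12 | [4,6-bis(benzyloxy)-3-bromo-2-fluorophenyl]lithium | [Li]c1c(F)c(Br)c(OCc2ccccc2)cc1OCc1ccccc1 | intermediate (not isolated)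
13 | lithium [4,6-bis(benzyloxy)-3-bromo-2-fluorophenyl](dimethylamino)methanolate (configuration undefined, lost on hydrolysis) | [Li+].[O-]C(N(C)C)c1c(F)c(Br)c(OCc2ccccc2)cc1OCc1ccccc1 | intermediate (not isolated)
14 | 3-lithio analogue of 13 (lithium in place of bromine) | [Li+].[O-]C(N(C)C)c1c(F)c([Li])c(OCc2ccccc2)cc1OCc1ccccc1 | intermediate (not isolated)
15 | dilithium bis(dimethylamino)methanolate of dialdehyde 16 | [Li+].[Li+].[O-]C(N(C)C)c1c(F)c(C([O-])N(C)C)c(OCc2ccccc2)cc1OCc1ccccc1 | intermediate (not isolated)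
16 | 4,6-bis(benzyloxy)-2-fluorobenzene-1,3-dicarbaldehyde (ring D electrophile) | O=Cc1c(F)c(C=O)c(OCc2ccccc2)cc1OCc1ccccc1 | intermediate
17 | 3-(benzyloxy)-2-[3,5-bis(benzyloxy)-2,6-diformylphenoxy]-6-iodo-5-(methoxymethoxy)phenyl 4-chlorobenzenesulfonate | COCOc1cc(OCc2ccccc2)c(Oc2c(C=O)c(OCc3ccccc3)cc(OCc3ccccc3)c2C=O)c(OS(=O)(=O)c2ccc(Cl)cc2)c1I | intermediate
18 | bis(formate) of 19 (formyloxy groups at d1 and d5) | COCOc1cc(OCc2ccccc2)c(Oc2c(OC=O)c(OCc3ccccc3)cc(OCc3ccccc3)c2OC=O)c(OS(=O)(=O)c2ccc(Cl)cc2)c1I | intermediate (not isolated)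
19 | 3-(benzyloxy)-2-[3,5-bis(benzyloxy)-2,6-dihydroxyphenoxy]-6-iodo-5-(methoxymethoxy)phenyl 4-chlorobenzenesulfonate (key-step precursor) | COCOc1cc(OCc2ccccc2)c(Oc2c(O)c(OCc3ccccc3)cc(OCc3ccccc3)c2O)c(OS(=O)(=O)c2ccc(Cl)cc2)c1I | intermediate
20 | c6-chloromagnesio bis(chloromagnesium phenoxide) of 19 | COCOc1cc(OCc2ccccc2)c(Oc2c(O[Mg]Cl)c(OCc3ccccc3)cc(OCc3ccccc3)c2O[Mg]Cl)c(OS(=O)(=O)c2ccc(Cl)cc2)c1[Mg]Cl | intermediate (not isolated)
21 | c5≡c6 aryne of ring C tethered to the ring D bis(chloromagnesium phenoxide) | COCOC1=CC(OCc2ccccc2)=C(Oc2c(O[Mg]Cl)c(OCc3ccccc3)cc(OCc3ccccc3)c2O[Mg]Cl)C#C1 | intermediate (not isolated)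
22 | c6-chloromagnesio dibenzodioxin, d5 chloromagnesium phenoxide | COCOc1cc(OCc2ccccc2)c2Oc3c(O[Mg]Cl)c(OCc4ccccc4)cc(OCc4ccccc4)c3Oc2c1[Mg]Cl | intermediate (not isolated)
23 | 4,7,9-tris(benzyloxy)-1-iodo-2-(methoxymethoxy)dibenzo[b,e][1,4]dioxin-6-ol (key-step product) | COCOc1cc(OCc2ccccc2)c2Oc3c(O)c(OCc4ccccc4)cc(OCc4ccccc4)c3Oc2c1I | intermediate
24 | 5-bromobenzene-1,3-diol | Oc1cc(O)cc(Br)c1 | starting material
25 | 1,3-bis(benzyloxy)-5-bromobenzene | Brc1cc(OCc2ccccc2)cc(OCc2ccccc2)c1 | intermediate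
26 | [3,5-bis(benzyloxy)phenyl]lithium | [Li]c1cc(OCc2ccccc2)cc(OCc2ccccc2)c1 | intermediate (not isolated)
27 | lithium [3,5-bis(benzyloxy)phenyl]tri(propan-2-yloxy)borate | [Li+].CC(C)O[B-](OC(C)C)(OC(C)C)c1cc(OCc2ccccc2)cc(OCc2ccccc2)c1 | intermediate (not isolated)
28 | [3,5-bis(benzyloxy)phenyl]boronic acid | OB(O)c1cc(OCc2ccccc2)cc(OCc2ccccc2)c1 | intermediate
29 | 5-bromo-2,4-dihydroxybenzaldehyde | O=Cc1cc(Br)c(O)cc1O | starting material
30 | 2,4-bis(benzyloxy)-5-bromobenzaldehyde | O=Cc1cc(Br)c(OCc2ccccc2)cc1OCc1ccccc1 | intermediate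
31 | 2,4-bis(benzyloxy)-5-bromophenyl formate | O=COc1cc(Br)c(OCc2ccccc2)cc1OCc1ccccc1 | intermediate (not isolated)
32 | 2,4-bis(benzyloxy)-5-bromophenol | Oc1cc(Br)c(OCc2ccccc2)cc1OCc1ccccc1 | intermediate
33 | 1,5-bis(benzyloxy)-2-[3,5-bis(benzyloxy)phenoxy]-4-bromobenzene (A–B bromide) | Brc1cc(Oc2cc(OCc3ccccc3)cc(OCc3ccccc3)c2)c(OCc2ccccc2)cc1OCc1ccccc1 | intermediate
34 | 2-{2,4-bis(benzyloxy)-5-[3,5-bis(benzyloxy)phenoxy]phenyl}-4,4,5,5-tetramethyl-1,3,2-dioxaborolane (A–B boronate) | CC1(C)OB(OC1(C)C)c1cc(Oc2cc(OCc3ccccc3)cc(OCc3ccccc3)c2)c(OCc2ccccc2)cc1OCc1ccccc1 | intermediate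
35 | 2,4,6-tris(benzyloxy)benzaldehyde | O=Cc1c(OCc2ccccc2)cc(OCc2ccccc2)cc1OCc1ccccc1 | intermediate
36 | 2,4,6-tris(benzyloxy)phenyl formate | O=COc1c(OCc2ccccc2)cc(OCc2ccccc2)cc1OCc1ccccc1 | intermediate (not isolated)
37 | 2,4,6-tris(benzyloxy)phenol | Oc1c(OCc2ccccc2)cc(OCc2ccccc2)cc1OCc1ccccc1 | intermediate
38 | N-{[2,4-bis(benzyloxy)-6-fluorophenyl]methylidene}-N-methylmethanaminium chloride | C[N+](C)=Cc1c(F)cc(OCc2ccccc2)cc1OCc1ccccc1.[Cl-] | intermediate (not isolated)
39 | 2,4-bis(benzyloxy)-6-fluorobenzaldehyde | O=Cc1c(F)cc(OCc2ccccc2)cc1OCc1ccccc1 | intermediate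
40 | 2,4-bis(benzyloxy)-6-[2,4,6-tris(benzyloxy)phenoxy]benzaldehyde | O=Cc1c(Oc2c(OCc3ccccc3)cc(OCc3ccccc3)cc2OCc2ccccc2)cc(OCc2ccccc2)cc1OCc1ccccc1 | intermediate
41 | 2,4-bis(benzyloxy)-6-[2,4,6-tris(benzyloxy)phenoxy]phenyl formate | O=COc1c(Oc2c(OCc3ccccc3)cc(OCc3ccccc3)cc2OCc2ccccc2)cc(OCc2ccccc2)cc1OCc1ccccc1 | intermediate (not isolated)
42 | 2,4-bis(benzyloxy)-6-[2,4,6-tris(benzyloxy)phenoxy]phenol (G–H phenol) | Oc1c(Oc2c(OCc3ccccc3)cc(OCc3ccccc3)cc2OCc2ccccc2)cc(OCc2ccccc2)cc1OCc1ccccc1 | intermediate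
43 | 1,5-bis(benzyloxy)-3-bromo-2-iodobenzene | Ic1c(Br)cc(OCc2ccccc2)cc1OCc1ccccc1 | intermediate
44 | 4,4',6,6'-tetrakis(benzyloxy)-2,2'-dibromo-1,1'-biphenyl (racemic axis) | Brc1cc(OCc2ccccc2)cc(OCc2ccccc2)c1-c1c(Br)cc(OCc2ccccc2)cc1OCc1ccccc1 | intermediate
45 | E–F–G–H bromide: 4,4',6,6'-tetrakis(benzyloxy)-2'-bromo-1,1'-biphenyl-2-yl ether of phenol 42 (racemic axis) | Brc1cc(OCc9ccccc9)cc(OCc9ccccc9)c1-c1c(OCc9ccccc9)cc(OCc9ccccc9)cc1Oc1c(OCc9ccccc9)cc(OCc9ccccc9)cc1Oc1c(OCc9ccccc9)cc(OCc9ccccc9)cc1OCc9ccccc9 | intermediate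
46 | A–B–C–D biaryl phenol: 4,7,9-tris(benzyloxy)-1-{2,4-bis(benzyloxy)-5-[3,5-bis(benzyloxy)phenoxy]phenyl}-2-(methoxymethoxy)dibenzo[b,e][1,4]dioxin-6-ol | COCOc1cc(OCc9ccccc9)c2Oc3c(O)c(OCc9ccccc9)cc(OCc9ccccc9)c3Oc2c1-c1cc(Oc2cc(OCc9ccccc9)cc(OCc9ccccc9)c2)c(OCc9ccccc9)cc1OCc9ccccc9 | intermediate
47 | eight-ring MOM ether: 46 with its d5 oxygen bonded to the ring E carbon of 45 that bore bromine (racemic E–F axis) | COCOc1cc(OCc9ccccc9)c2Oc3c(Oc4cc(OCc9ccccc9)cc(OCc9ccccc9)c4-c4c(OCc9ccccc9)cc(OCc9ccccc9)cc4Oc4c(OCc9ccccc9)cc(OCc9ccccc9)cc4Oc4c(OCc9ccccc9)cc(OCc9ccccc9)cc4OCc9ccccc9)c(OCc9ccccc9)cc(OCc9ccccc9)c3Oc2c1-c1cc(Oc2cc(OCc9ccccc9)cc(OCc9ccccc9)c2)c(OCc9ccccc9)cc1OCc9ccccc9 | intermediate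
48 | eight-ring c1 phenol: 47 with OH in place of the MOM ether | Oc1cc(OCc9ccccc9)c2Oc3c(Oc4cc(OCc9ccccc9)cc(OCc9ccccc9)c4-c4c(OCc9ccccc9)cc(OCc9ccccc9)cc4Oc4c(OCc9ccccc9)cc(OCc9ccccc9)cc4Oc4c(OCc9ccccc9)cc(OCc9ccccc9)cc4OCc9ccccc9)c(OCc9ccccc9)cc(OCc9ccccc9)c3Oc2c1-c1cc(Oc2cc(OCc9ccccc9)cc(OCc9ccccc9)c2)c(OCc9ccccc9)cc1OCc9ccccc9 | intermediate
49 | hexadeca-O-benzyl ether of the target (all sixteen hydroxyls as benzyl ethers, furan closed) | c1(OCc9ccccc9)cc(OCc9ccccc9)cc(Oc2c(OCc9ccccc9)cc(OCc9ccccc9)c3c2oc2cc(OCc9ccccc9)c4c(c23)Oc2c(OCc9ccccc9)cc(OCc9ccccc9)c(Oc3cc(OCc9ccccc9)cc(OCc9ccccc9)c3-c3c(OCc9ccccc9)cc(OCc9ccccc9)cc3Oc3c(OCc9ccccc9)cc(OCc9ccccc9)cc3Oc3c(OCc9ccccc9)cc(OCc9ccccc9)cc3OCc9ccccc9)c2O4)c1 | intermediate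
50 | CNP0192765.0 | Oc1cc(O)cc(Oc2c(O)cc(O)c3c2oc2cc(O)c4c(c23)Oc2c(O)cc(O)c(Oc3cc(O)cc(O)c3-c3c(O)cc(O)cc3Oc3c(O)cc(O)cc3Oc3c(O)cc(O)cc3O)c2O4)c1 | target

Total step count: 30. Longest linear sequence: 13 steps from 1 (steps 1, 2, 3, 4, 5, 9, 10, 11, 26, 27, 28, 29, 30).

Steps most likely to fail

Step 11. The tethered magnesium phenoxide is a weak nucleophile. The aryne may therefore be consumed by addition of iPrMgCl or of a second molecule before ring closure. Sulfonyl transfer to ring D before elimination, or oxidation of the free d5 phenoxide during the iodine quench, would erode the step further. The fallback avoids the aryne altogether; it sets out from 4 and comes back at 46.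
- Phenol 4 is converted with Tf2O and pyridine into the iodo triflate aldehyde F1.
- The iodide of F1 is coupled with boronate 34 ahead of the triflate (Pd(PPh3)4, K3PO4, dioxane) to give the A–B–C triflate aldehyde F2.
- Baeyer–Villiger oxidation and methanolysis give the c4 phenol F3.
- SNAr of F3 on dialdehyde 16 gives the ether dialdehyde F4.
- A double Baeyer–Villiger oxidation with methanolysis gives the bis-phenol triflate F5.
- An intramolecular palladium-catalysed C–O coupling joins the c5 triflate to one of the two equivalent ring D hydroxyls (Pd2(dba)3, t-BuXPhos, K3PO4, toluene, 100 °C). This closes the dioxin and gives 46.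

Step 29. Palladation has to take place at b6–H, a C–H bond squeezed between the biaryl bond and the ring A ether. The oxidant may instead degrade the electron-rich para-aryloxyphenol or attack benzylic positions. The fallback is a non-oxidative closure on a fluoride; it sets out from 11 and 23 and comes back at 49.
- Dibromide 11 is desymmetrised by one bromine–lithium exchange (n-BuLi, −78 °C), then B(OMe)3 and H2O2, to give the bromofluorophenol F6.
- Chan–Lam coupling of F6 with 28 gives the fluorinated A–B bromide F7, and Miyaura borylation gives the fluorinated A–B boronate F8.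
- Suzuki coupling of F8 with 23 gives the fluoro biaryl F9, and catalytic HCl in MeOH removes the MOM group to give the fluoro biaryl diol F10.
- Cs2CO3 in NMP at 140 °C closes the furan by intramolecular SNAr of the c1 phenoxide on the b6 fluoride, a closure known for 2'-fluorobiphenyl-2-ols. The product is the A–B–C–D dibenzofuran phenol F11.
- Ullmann coupling of F11 with bromide 45 under the conditions of step 27 gives 49.

Step 27. A di-ortho-substituted phenoxide on a large fragment has to meet a bromide that is ortho to a bulky, fully substituted aryl group. Slow C–O bond formation may therefore lose out to hydrodebromination and phenol oxidation. The fallback moves the point of convergence; it sets out from 46 and 44 and comes back at 47.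
- Phenol 46 is first coupled with a large excess of the small, cheap, symmetric dibromide 44 (CuI, picolinic acid, K3PO4), which drives the valuable partner to conversion and gives the six-ring bromide F12.
- The smaller G–H phenol 42, used in excess, is then attached to F12 in a second Ullmann etherification to give 47.

Further compounds
F1 | step 11 | 3-(benzyloxy)-2-formyl-6-iodo-5-(methoxymethoxy)phenyl trifluoromethanesulfonate | O=Cc1c(OS(=O)(=O)C(F)(F)F)c(I)c(OCOC)cc1OCc1ccccc1
F2 | step 11 | 3-(benzyloxy)-6-{2,4-bis(benzyloxy)-5-[3,5-bis(benzyloxy)phenoxy]phenyl}-2-formyl-5-(methoxymethoxy)phenyl trifluoromethanesulfonate | O=Cc1c(OS(=O)(=O)C(F)(F)F)c(-c2cc(Oc3cc(OCc9ccccc9)cc(OCc9ccccc9)c3)c(OCc9ccccc9)cc2OCc9ccccc9)c(OCOC)cc1OCc9ccccc9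
F3 | step 11 | 3-(benzyloxy)-6-{2,4-bis(benzyloxy)-5-[3,5-bis(benzyloxy)phenoxy]phenyl}-2-hydroxy-5-(methoxymethoxy)phenyl trifluoromethanesulfonate | Oc1c(OS(=O)(=O)C(F)(F)F)c(-c2cc(Oc3cc(OCc9ccccc9)cc(OCc9ccccc9)c3)c(OCc9ccccc9)cc2OCc9ccccc9)c(OCOC)cc1OCc9ccccc9
F4 | step 11 | F3 with its hydroxyl oxygen bonded to C2 of 4,6-bis(benzyloxy)benzene-1,3-dicarbaldehyde | O=Cc1c(OCc9ccccc9)cc(OCc9ccccc9)c(C=O)c1Oc1c(OS(=O)(=O)C(F)(F)F)c(-c2cc(Oc3cc(OCc9ccccc9)cc(OCc9ccccc9)c3)c(OCc9ccccc9)cc2OCc9ccccc9)c(OCOC)cc1OCc9ccccc9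
F5 | step 11 | F4 with both formyl groups replaced by hydroxyl groups | Oc1c(OCc9ccccc9)cc(OCc9ccccc9)c(O)c1Oc1c(OS(=O)(=O)C(F)(F)F)c(-c2cc(Oc3cc(OCc9ccccc9)cc(OCc9ccccc9)c3)c(OCc9ccccc9)cc2OCc9ccccc9)c(OCOC)cc1OCc9ccccc9
F6 | step 29 | 4,6-bis(benzyloxy)-3-bromo-2-fluorophenol | Oc1c(F)c(Br)c(OCc2ccccc2)cc1OCc1ccccc1
F7 | step 29 | 1,5-bis(benzyloxy)-2-[3,5-bis(benzyloxy)phenoxy]-4-bromo-3-fluorobenzene | Brc1c(F)c(Oc2cc(OCc9ccccc9)cc(OCc9ccccc9)c2)c(OCc9ccccc9)cc1OCc9ccccc9
F8 | step 29 | 2-{4,6-bis(benzyloxy)-3-[3,5-bis(benzyloxy)phenoxy]-2-fluorophenyl}-4,4,5,5-tetramethyl-1,3,2-dioxaborolane | CC1(C)OB(OC1(C)C)c1c(F)c(Oc2cc(OCc9ccccc9)cc(OCc9ccccc9)c2)c(OCc9ccccc9)cc1OCc9ccccc9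
F9 | step 29 | 46 with fluorine in place of hydrogen at b6 | COCOc1cc(OCc9ccccc9)c2Oc3c(O)c(OCc9ccccc9)cc(OCc9ccccc9)c3Oc2c1-c1c(F)c(Oc2cc(OCc9ccccc9)cc(OCc9ccccc9)c2)c(OCc9ccccc9)cc1OCc9ccccc9
F10 | step 29 | F9 with OH in place of the MOM ether at c1 | Oc1cc(OCc9ccccc9)c2Oc3c(O)c(OCc9ccccc9)cc(OCc9ccccc9)c3Oc2c1-c1c(F)c(Oc2cc(OCc9ccccc9)cc(OCc9ccccc9)c2)c(OCc9ccccc9)cc1OCc9ccccc9
F11 | step 29 | A–B–C–D dibenzofuran-fused dibenzodioxin, hepta-O-benzyl, free OH at d5 | c1(OCc9ccccc9)cc(OCc9ccccc9)cc(Oc2c(OCc9ccccc9)cc(OCc9ccccc9)c3c2oc2cc(OCc9ccccc9)c4c(c23)Oc2c(OCc9ccccc9)cc(OCc9ccccc9)c(O)c2O4)c1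
F12 | step 27 | 46 with its d5 oxygen bonded to C2 of the 4,4',6,6'-tetrakis(benzyloxy)-2'-bromo-1,1'-biphenyl unit | COCOc1cc(OCc9ccccc9)c2Oc3c(Oc4cc(OCc9ccccc9)cc(OCc9ccccc9)c4-c4c(Br)cc(OCc9ccccc9)cc4OCc9ccccc9)c(OCc9ccccc9)cc(OCc9ccccc9)c3Oc2c1-c1cc(Oc2cc(OCc9ccccc9)cc(OCc9ccccc9)c2)c(OCc9ccccc9)cc1OCc9ccccc9
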